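Take as your unit the monomer in chains per molecule of initiator charged. Call it u: the units per initiator 16.4, pooled below from the two earlier runs.

| flask | free monomer | initiator | remark | time |
|---|---|---|---|---|
| Monday's | 0.40 M (fed, over 10 h) | 1 mM | run made earlier; the fed solution adds 0.20 times the starting volume |  |
| Sunday's | 0.40 M (fed, over 10 h) | 1.5 mM | run made earlier; the fed solution adds 0.20 times the starting volume |  |
| flask | 0.40 M (fed, over 10 h) | 2.0 mM | the fed solution adds 0.20 times the starting volume | 12 h |

| run | time / h | monomer in chains / % | free monomer / % |
|---|---|---|---|
| Monday's | 1.50 | 0 | 16.8 |
| Monday's | 3.00 | 0.5 | 29.8 |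
| Monday's | 5.00 | 0.2 | 49.2 |
| Monday's | 6.00 | 0.7 | 58.3 |
| Monday's | 8.00 | 1.7 | 79.3 |
| Monday's | 10.0 | 2.2 | 98.0 |
| Monday's | 12.0 | 4.9 | 96.2 |
| Sunday's | 1.00 | 0 | 8.1 |
| Sunday's | 1.33 | 0 | 12.5 |
| Sunday's | 2.00 | 0 | 19.3 |
| Sunday's | 3.00 | 0.4 | 30.3 |
| Sunday's | 5.00 | 1.5 | 50.0 |
| Sunday's | 8.00 | 1.8 | 76.5 |
| Sunday's | 12.0 | 5.6 | 94.4 |

(scatter of a reading: 1 percentage point)

1. average number of monomer units in a chain (chains begun, living or dead) at 12 h
2. part of the free monomer that has reacted at 12 h

- amounts are per litre of the starting volume; all of the dose is in the solution fed
- the average divides the monomer in chains by the number of chains begun, living and dead together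
- the earlier runs do not show the number of chains; that part of a forecast is a guess
- percentages count the whole charge, also what has not yet gone in

The feed is the same in all three flasks, so you can solve two extreme versions in your head. In the first, monomer in chains ignores the initiator, and the flask stays at the mean of the two readings at 12 h, 5.25 %. In the second, monomer in chains follows the initiator in proportion, so u is the same in each run. The two readings differ by 0.7 percentage points, with a scatter of 1 point, so they cannot choose. I lean to the second; that is my choice, not a reading. A line through zero, pooled over both runs, gives u = 16.4, so my estimate for the flask is 8.18 %.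

Now put that answer back in. Free monomer then ends near 91.8 %, against Sunday's 94.4 %. If the rate goes with free monomer, scaling by that ratio gives 7.96 %.

If a chain takes one initiator to begin, chains begun cannot outnumber the initiator charged, so u is the floor of the average. Each initiator that begins no chain raises it. The runs do not show that share, so I commit to 7.96 % and an average above 15.9.

The forecast says 16 units and 6.6 %, and its ground for the first is this: “The early lag hints at incomplete initiation”.

    free monomer + initiator → living end + monomer in chains (k = 0.00733 /M/min)
    free monomer + living end → monomer in chains + living end, rate k2*[living end]*[free monomer] (k = 0.607 /M/min)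
    monomer in chains + living end → free monomer + living end, rate k3*[living end] as long as [monomer in chains] is above zero (k = 0.0198 /min)
    initiator → spent initiator (k = 0.00181 /min)

The flask gives 8.22 % reacted and 51.2 units a chain. At 12.0 h spent initiator stands at 9.70 × 10⁻⁴ M, more than the living end at 5.35 × 10⁻⁴ M. Since u is about a third of that average, on this reckoning about a third of the flask's charged initiator began a chain. The run with twice the initiator gives 49.0 units a chain, 2.99 times u.

All runs were computed for substances that don't exist, and the scatter is random.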